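Remark on the chemistry: atoms are labelled along the chain from C1 (ester carbonyl) to C18 (brominated alkyne carbon), and the ring CH2 is C19. The SMILES is read as 5R,6R (trans ring), 7R, 15S, 8E, 10E. Compounds 1, 2, 5, 11 and 13 are taken as commercial.

## Structural features

- The target is an unbranched C18 chain, methyl ester at C1 and bromoalkyne at C17≡C18. It carries methyl groups at C7, C11 and C15 and one ring, a trans-1,2-disubstituted cyclopropane made of C5, C6 and C19.
- C5, C6 and C7 are contiguous stereocentres. C7 is both cyclopropylcarbinyl and allylic to the E,E-diene C8=C9–C10=C11, whose C10=C11 bond is trisubstituted.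
- C15 lies eight bonds from C7, beyond any relay, so it must be bought or set on its own.
- Several groups are fragile:
  - the bromoalkyne is sensitive to Pd(0), Ru carbenes, organolithiums and hydrides;
  - the electron-rich diene is sensitive to acids and electrophiles;
  - a cation or radical at C7 would open the ring;
  - the methyl ester is sensitive to hard nucleophiles.
- The real difficulty is the C5/C6/C7 triad. The finished ring has no heteroatom to direct a methylene transfer, C6 cannot serve as an SN2 electrophile, and the ring-to-C7 relationship must be absolute.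
- The key step exploits one feature. Without the C5–C6 bond, C1–C2–C3–C4–C5–C19–C6 is a plain linear heptanoate in which C6, C19 and C5 are the carbonyl, α and β carbons of an enal.
- In that open form, C6–C7(CH3)–C8=C9 is a syn-crotylation retron whose carbinol C–O bond stands for the ring bond, and C5 is a conjugate-borylation site. The two centres, 1,3 across C19, are closed to the ring with inversion at both.

## Logic of the disconnections

**25 ⇒ 23.** The C18–Br bond is exchanged for C18–Si. The bromoalkyne would not survive Pd(0), Ru carbenes or organolithiums, so it comes last. The gain is that every C–C bond can be made on a robust silylalkyne. The demand is a bromination that spares the diene.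

**23 ⇒ 12 + 22.** The C9–C10 sp2–sp2 bond is cut. This splits the molecule into halves of equal length, separates the triad from C15, and uses two alkenes of fixed geometry. The demand is a stereoretentive coupling under a base that the ester tolerates.

**12 ⇒ 10 + 11.** The C8=C9 double bond is cut by metathesis. The vinyl group left by the crotylation becomes the coupling handle in one step. The demand is E-selectivity on an allylically branched alkene.

**10 ⇒ 8 (through 9).** The ring bond C5–C6 is cut; this is the key disconnection. In one sentence: the trans-cyclopropane is closed by a double-inversion 1,3-elimination of the aryl ate complex of an acyclic γ-tosyloxy secondary boronic ester that already holds C5, C6 and C7. The ring disappears and three stereocentres become an open 1,3-anti/1,2-syn array that standard acyclic methods can build. The demand is a stereospecific 3-exo-tet closure without a cation at C6 and without harm to the ester.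

**8 ⇒ 7 ⇒ 4 + 5.** The O–S bond and then C6–C7 are cut. C6 and C7 arise together from a closed transition state. The gain is a linear aldehyde and a four-carbon reagent. The demand is syn selectivity, Si-face attack on C6, and no oxidative work-up, because the C5–B bond must survive.

**4 ⇒ 3.** The C5–B bond is cut. C5 is the β carbon of the enal, so the nucleofuge for the key step is installed by catalysis in one step. The demand is 1,4- over 1,2-addition and delivery to the Si face of C5.

**3 ⇒ 1 + 2.** The C5=C19 double bond is cut by metathesis. The ester is present from the first step and never needs protection.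

**22 ⇒ 20.** The C11–CH3 and C10–I bonds are cut. Syn carbometalation of a terminal alkyne fixes the trisubstituted E geometry in one operation. The demand is that the other alkyne stays inert, which the bulky silyl group ensures.

**20 ⇒ 19 ⇒ 18 ⇒ 16.** The C11–C12 bond (acetylide alkylation), the C12–I/O exchange and the C12=C(CH3)2 cleavage are taken in turn. The isopropylidene end of the terpene is traded for the two-carbon alkyne. The demand is chemoselective alkene cleavage beside an alkyne.

**16 ⇒ 14 ⇒ 13.** The C18–Si bond and C17≡C18 are cut, a one-carbon homologation of the aldehyde. C12–C17 and the C15 methyl and stereocentre are bought in 13. C15 is β to the formyl group and cannot epimerise.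

## Other disconnections considered

**Alternative 1:** This is the first idea that comes to mind.
- Cut: C5–C19 and C6–C19, that is, methylene transfer to an E-alkene C5=C6, with the halves joined at C9–C10 as here.
- Forward key step: a Charette-type dioxaborolane-directed Simmons–Smith cyclopropanation after 1,2-reduction of 3, to give the cyclopropylmethanol A1.
- Structural problem: the directing hydroxyl must sit on C7, exactly where a methyl- and vinyl-bearing stereocentre is needed.
- Consequence: C7 has to be rebuilt by oxidation, one-carbon homologation, attachment and removal of an auxiliary, and enolate methylation. This leads to the epimerisable aldehyde A2 before C8=C9 can be made.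
- No shortcut: direct substitution at an activated C7 fails because cyclopropylcarbinyl cations and radicals open.
- Economy: the plan needs two stoichiometric chiral controllers and about ten steps for C1–C9, against six in the chosen plan.

**Alternative 2:**
- Cut: C6–C7 and C5–C19, with C19 mapped on a carboxyl carbon.
- Forward key step: a chelated dianionic ester-enolate Claisen rearrangement of the (Z)-crotyl β-hydroxy ester A3 to the acid A4. The C5 carbinol relays to C6 and C7 in one event. Reduction of C19 and closure C19→C5 would follow.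
- First ground against it: a C5 alkoxide five atoms from a C1 ester lactonises, so C1 must be carried as a silyl ether and re-oxidised later, at a cost of three steps.
- Second ground: the chelated dianion is attacked anti to its chain (Fráter–Seebach sense) and gives the 5,6-anti acid. Closure with inversion at C5 needs 5,6-syn for a trans ring, so one more inversion is required.
- Third ground: the correct C6/C7 relation forces the crotyl methyl into an axial position of the chair.
- Economy: about twelve steps would be needed to reach 10.

**Alternative 3:**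
- Cut: C6–C7 and C5–C19 in one flask.
- Forward key step: crotylzincation (zinca-Claisen) of the alkenyllithium from the γ-iodo allylic ether A5. The 1,1-dimetallic at C19 then undergoes 1,3-elimination on the C5–O bond, and the cyclopropylzinc is protonated.
- Appeal: on paper this is the most powerful plan.
- Stereochemical conflict: fluxional crotylzinc reacts through its E form in the chair. An E-alkenylmetal (Felkin-type attack, then inversion at C5) should give the trans ring but the C7 epimer A6. A Z-alkenylmetal would give the right C6/C7 relation, but attack anti to the chain in its chelated conformer leads after inversion to the cis ring.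
- Compatibility: t-BuLi and allylzinc also rule out the ester.

Key step: step 5

## Steps

Step 1
Reactants: 1 methyl hex-5-enoate; 2 (E)-but-2-enal
Product: 3 methyl (E)-7-oxohept-5-enoate
Conditions: Hoveyda–Grubbs II (2 mol %), 2 (5 equiv), CH2Cl2, 40 °C
Reagents that add atoms: none
Why: Olefin cross-metathesis of a reactive terminal alkene with an electron-poor enal partner; excess 2 suppresses homodimerisation and the E-enal is the thermodynamic product. The ester is inert to the Ru carbene.

Step 2
Reactants: 3 methyl (E)-7-oxohept-5-enoate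
Product: 4 methyl (5S)-7-oxo-5-(4,4,5,5-tetramethyl-1,3,2-dioxaborolan-2-yl)heptanoate
Conditions: B2pin2 (1.1 equiv), chiral C1-symmetric imidazolinium salt (5 mol %), DBU (20 mol %), MeOH (60 equiv), THF, 22 °C
Reagents that add atoms: bis(pinacolato)diboron CC1(C)OB(OC1(C)C)B1OC(C)(C)C(C)(C)O1
Why: NHC-catalysed enantioselective boron conjugate addition, a reaction type established for acyclic enals; the catalyst enantiomer is chosen so that the NHC·diboron adduct delivers Bpin to the Si face of C5, which sets 5S, and MeOH protonates the boron enolate. The soft sp3–sp2 diboron adduct prefers 1,4- to 1,2-addition and leaves the saturated ester alone.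

Step 3
Reactants: 4 methyl (5S)-7-oxo-5-(pinacolatoboryl)heptanoate; 5 (Z)-crotylboronic acid pinacol ester
Product: 7 methyl (5S,7R,8R)-7-hydroxy-8-methyl-5-(4,4,5,5-tetramethyl-1,3,2-dioxaborolan-2-yl)dec-9-enoate (target atoms C5 S, C6 R, C7 R; B/OH 1,3-anti, OH/CH3 syn), via O-boryl borate ester 6 (not isolated)
Conditions: 5 (1.2 equiv), (S)-TRIP phosphoric acid (5 mol %), 4 Å MS, toluene, −30 °C; aq. NaHCO3
Reagents that add atoms: none
Why: Chiral phosphoric acid-catalysed crotylboration through a closed Zimmerman–Traxler chair: the Z-crotyl geometry gives the C6/C7 syn relation, and the catalyst antipode is chosen for attack on the Si face of C6, which sets both centres. No oxidative work-up is needed, so the C5–B bond survives, and material from the minor enantiomer of 4 ends as a diastereomer of 7 that can be removed by chromatography.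

Step 4
Reactants: 7 methyl (5S,7R,8R)-7-hydroxy-8-methyl-5-(pinacolatoboryl)dec-9-enoate
Product: 8 methyl (5S,7R,8R)-8-methyl-7-[(4-methylbenzenesulfonyl)oxy]-5-(4,4,5,5-tetramethyl-1,3,2-dioxaborolan-2-yl)dec-9-enoate
Conditions: TsCl, Et3N, Me3N·HCl (cat.), CH2Cl2, 0 °C
Reagents that add atoms: 4-toluenesulfonyl chloride Cc1ccc(cc1)S(Cl)(=O)=O
Why: Amine-catalysed O-sulfonylation of a secondary alcohol; the C6–O bond is not touched, so the configuration is kept. A tosylate is preferred to a mesylate because it has no acidic α-hydrogens for the organolithium of step 5.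

Step 5
Reactants: 8 methyl (5S,7R,8R)-8-methyl-7-(tosyloxy)-5-(pinacolatoboryl)dec-9-enoate
Product: 10 methyl 4-{(1R,2R)-2-[(2R)-but-3-en-2-yl]cyclopropyl}butanoate, via lithium phenylboronate complex 9 (not isolated)
Conditions: PhLi (1.0 equiv), THF, −78 °C, 30 min; then −78 → 40 °C
Reagents that add atoms: none
Why: PhLi should add to the vacant boron p orbital of 8 at −78 °C faster than to the ester or the sulfonate (the same kinetic order that allows in-situ borate trapping of ester-bearing aryllithiums), so 9 forms and no free base or nucleophile is left on warming. In 9 the electron-rich C5–B σ bond attacks C6 with its back lobe while tosylate leaves from the opposite side of C6, through the W-shaped array B–C5–C19–C6–O, and PhBpin and LiOTs are released. The closest known reaction type is the γ-elimination of γ-halo- and γ-sulfonyloxyalkylboron ate complexes to cyclopropanes (the hydroboration/base cyclopropane synthesis), which is stereospecific with inversion at both carbons; aryl ate complexes of secondary pinacol boronic esters likewise meet carbon electrophiles by SE2 inversion. The only ring closed is the cyclopropane C5–C19–C6, in the 3-exo-tet mode. C5 is controlled by the 5S C–B centre (inversion to 5R) and C6 by the carbinol centre of step 3 (inversion to 6R); C7 is untouched, so its relation to the ring is the one fixed by the syn-crotylation. Because boron and tosylate are 1,3-anti in 8, the W conformer holds the C4 chain and the C7 branch on opposite faces without syn-pentane strain, and only the trans ring can arise from it. The step needs closure to win over E2 loss of TsOH toward the allylic C7–H, over ionisation at C6 and over attack at C1: the absence of free base, the non-ionising medium, a sulfonate without acidic hydrogens and the entropic advantage of three-ring closure secure this.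

Step 6
Reactants: 10 methyl 4-{(1R,2R)-2-[(2R)-but-3-en-2-yl]cyclopropyl}butanoate; 11 vinylboronic acid pinacol ester
Product: 12 methyl 4-{(1R,2R)-2-[(2R,3E)-4-(4,4,5,5-tetramethyl-1,3,2-dioxaborolan-2-yl)but-3-en-2-yl]cyclopropyl}butanoate
Conditions: 11 (3 equiv), Grubbs II (5 mol %), CH2Cl2, 40 °C
Reagents that add atoms: none
Why: Cross-metathesis of a terminal alkene with vinyl-Bpin, which is known to give E-alkenylboronates; the bulky Bpin group enforces E geometry. Alkylcyclopropanes and esters are inert to the catalyst, and C9 of the target comes from 11.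

Step 7
Reactants: 13 (S)-citronellal [(3S)-3,7-dimethyloct-6-enal]
Product: 14 (4S)-1,1-dibromo-4,8-dimethylnona-1,7-diene
Conditions: CBr4, PPh3, CH2Cl2, 0 °C
Reagents that add atoms: carbon tetrabromide BrC(Br)(Br)Br
Why: Ramirez dibromo-olefination (first stage of the Corey–Fuchs sequence), a Wittig-type reaction that is selective for the aldehyde. C15 is β to the carbonyl and is not at risk.

Step 8
Reactants: 14 (4S)-1,1-dibromo-4,8-dimethylnona-1,7-diene
Product: 16 [(4S)-4,8-dimethylnon-7-en-1-yn-1-yl]tri(propan-2-yl)silane, via lithium acetylide 15 (not isolated)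
Conditions: n-BuLi (2.1 equiv), THF, −78 → 0 °C; TIPSOTf, −78 → 23 °C
Reagents that add atoms: triisopropylsilyl trifluoromethanesulfonate CC(C)[Si](OS(=O)(=O)C(F)(F)F)(C(C)C)C(C)C
Why: Second stage of the Corey–Fuchs reaction (Br/Li exchange, 1,2-shift, deprotonation), followed by C-silylation of the acetylide. The TIPS group is chosen to withstand steps 11–13.

Step 9
Reactants: 16 [(4S)-4,8-dimethylnon-7-en-1-yn-1-yl]tri(propan-2-yl)silane
Product: 18 (4S)-4-methyl-7-[tri(propan-2-yl)silyl]hept-6-yn-1-ol, via aldehyde 17 (not isolated)
Conditions: O3, CH2Cl2/MeOH, Sudan III, −78 °C; NaBH4, −78 → 0 °C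
Reagents that add atoms: ozone [O-][O+]=O
Why: Ozonolysis with reductive work-up; the electron-rich trisubstituted alkene reacts far faster than a hindered silylalkyne, and the indicator dye marks the end point.

Step 10
Reactants: 18 (4S)-4-methyl-7-[tri(propan-2-yl)silyl]hept-6-yn-1-ol
Product: 19 [(4S)-7-iodo-4-methylhept-1-yn-1-yl]tri(propan-2-yl)silane
Conditions: I2, PPh3, imidazole, CH2Cl2, 0 °C
Reagents that add atoms: iodine II
Why: Appel-type iodination of a primary alcohol through the alkoxyphosphonium salt; no stereocentre is involved.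

Step 11
Reactants: 19 [(4S)-7-iodo-4-methylhept-1-yn-1-yl]tri(propan-2-yl)silane
Product: 20 [(4S)-4-methylnona-1,8-diyn-1-yl]tri(propan-2-yl)silane
Conditions: HC≡CLi·H2NCH2CH2NH2, DMSO, 10 → 23 °C
Reagents that add atoms: lithium acetylide–ethylenediamine complex [Li]C#C.NCCN
Why: SN2 alkylation of lithium acetylide by an unhindered primary iodide; the TIPS-alkyne resists desilylation under these conditions.

Step 12
Reactants: 20 [(4S)-4-methylnona-1,8-diyn-1-yl]tri(propan-2-yl)silane
Product: 22 [(4S,8E)-9-iodo-4,8-dimethylnon-8-en-1-yn-1-yl]tri(propan-2-yl)silane, via alkenylalane 21 (not isolated)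
Conditions: Me3Al, Cp2ZrCl2 (25 mol %), CH2Cl2, 0 → 23 °C; I2, THF, −30 °C
Reagents that add atoms: trimethylaluminium C[Al](C)C; iodine II
Why: Negishi zirconium-catalysed carboalumination adds CH3 and Al syn across the terminal alkyne with Al at C10, and iodinolysis proceeds with retention, which fixes the E geometry of C10=C11. The TIPS-capped internal alkyne is too hindered to react.

Step 13
Reactants: 12 methyl 4-{(1R,2R)-2-[(2R,3E)-4-(pinacolatoboryl)but-3-en-2-yl]cyclopropyl}butanoate; 22 [(4S,8E)-9-iodo-4,8-dimethylnon-8-en-1-yn-1-yl]tri(propan-2-yl)silane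
Product: 23 methyl 4-{(1R,2R)-2-[(2R,3E,5E,10S)-6,10-dimethyl-13-[tri(propan-2-yl)silyl]trideca-3,5-dien-12-yn-2-yl]cyclopropyl}butanoate
Conditions: Pd(dppf)Cl2 (5 mol %), K3PO4 (aq.), THF, 23 → 40 °C
Reagents that add atoms: none
Why: Suzuki–Miyaura alkenyl–alkenyl coupling with retention at both partners gives the E,E-diene. Aqueous phosphate at mild temperature spares the methyl ester and the TIPS-alkyne, and C7 is not acidic enough to epimerise.

Step 14
Reactants: 23 methyl 4-{(1R,2R)-2-[(2R,3E,5E,10S)-6,10-dimethyl-13-[tri(propan-2-yl)silyl]trideca-3,5-dien-12-yn-2-yl]cyclopropyl}butanoate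
Product: 25 methyl 4-{(1R,2R)-2-[(2R,3E,5E,10S)-13-bromo-6,10-dimethyltrideca-3,5-dien-12-yn-2-yl]cyclopropyl}butanoate, via silver acetylide 24 (not isolated)
Conditions: AgF, NBS, MeCN, 23 °C, dark
Reagents that add atoms: N-bromosuccinimide BrN1C(=O)CCC1=O
Why: Silver fluoride-mediated desilylative bromination of a TIPS-alkyne: fluoride removes silicon, and the silver acetylide is brominated by NBS much faster than an alkene is attacked in a non-acidic medium in the dark. No stereocentre is touched.

## Compound list

1 | methyl hex-5-enoate | COC(=O)CCCC=C | starting material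
2 | (E)-but-2-enal | C/C=C/C=O | starting material
3 | methyl (E)-7-oxohept-5-enoate | COC(=O)CCC/C=C/C=O | intermediate
4 | methyl (5S)-7-oxo-5-(4,4,5,5-tetramethyl-1,3,2-dioxaborolan-2-yl)heptanoate | COC(=O)CCC[C@@H](CC=O)B1OC(C)(C)C(C)(C)O1 | intermediate
5 | 2-[(Z)-but-2-en-1-yl]-4,4,5,5-tetramethyl-1,3,2-dioxaborolane | C/C=C\CB1OC(C)(C)C(C)(C)O1 | starting material
6 | O-(pinacolatoboryl) borate ester of 7 | COC(=O)CCC[C@@H](C[C@@H](OB1OC(C)(C)C(C)(C)O1)[C@H](C)C=C)B1OC(C)(C)C(C)(C)O1 | intermediate
7 | methyl (5S,7R,8R)-7-hydroxy-8-methyl-5-(4,4,5,5-tetramethyl-1,3,2-dioxaborolan-2-yl)dec-9-enoate | COC(=O)CCC[C@@H](C[C@@H](O)[C@H](C)C=C)B1OC(C)(C)C(C)(C)O1 | intermediate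
8 | methyl (5S,7R,8R)-8-methyl-7-[(4-methylbenzenesulfonyl)oxy]-5-(4,4,5,5-tetramethyl-1,3,2-dioxaborolan-2-yl)dec-9-enoate | COC(=O)CCC[C@@H](C[C@@H](OS(=O)(=O)c1ccc(C)cc1)[C@H](C)C=C)B1OC(C)(C)C(C)(C)O1 | intermediate
9 | lithium B-phenyl ate complex of 8 | [Li+].COC(=O)CCC[C@@H](C[C@@H](OS(=O)(=O)c1ccc(C)cc1)[C@H](C)C=C)[B-]1(c2ccccc2)OC(C)(C)C(C)(C)O1 | intermediate
10 | methyl 4-{(1R,2R)-2-[(2R)-but-3-en-2-yl]cyclopropyl}butanoate | COC(=O)CCC[C@@H]1C[C@H]1[C@H](C)C=C | intermediate
11 | 2-ethenyl-4,4,5,5-tetramethyl-1,3,2-dioxaborolane | C=CB1OC(C)(C)C(C)(C)O1 | starting material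
12 | methyl 4-{(1R,2R)-2-[(2R,3E)-4-(4,4,5,5-tetramethyl-1,3,2-dioxaborolan-2-yl)but-3-en-2-yl]cyclopropyl}butanoate | COC(=O)CCC[C@@H]1C[C@H]1[C@H](C)/C=C/B2OC(C)(C)C(C)(C)O2 | intermediate
13 | (3S)-3,7-dimethyloct-6-enal, (S)-citronellal | CC(C)=CCC[C@H](C)CC=O | starting material
14 | (4S)-1,1-dibromo-4,8-dimethylnona-1,7-diene | CC(C)=CCC[C@H](C)CC=C(Br)Br | intermediate
15 | [(4S)-4,8-dimethylnon-7-en-1-yn-1-yl]lithium | CC(C)=CCC[C@H](C)CC#C[Li] | intermediate
16 | [(4S)-4,8-dimethylnon-7-en-1-yn-1-yl]tri(propan-2-yl)silane | CC(C)=CCC[C@H](C)CC#C[Si](C(C)C)(C(C)C)C(C)C | intermediate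
17 | (4S)-4-methyl-7-[tri(propan-2-yl)silyl]hept-6-ynal | O=CCC[C@H](C)CC#C[Si](C(C)C)(C(C)C)C(C)C | intermediate
18 | (4S)-4-methyl-7-[tri(propan-2-yl)silyl]hept-6-yn-1-ol | OCCC[C@H](C)CC#C[Si](C(C)C)(C(C)C)C(C)C | intermediate
19 | [(4S)-7-iodo-4-methylhept-1-yn-1-yl]tri(propan-2-yl)silane | ICCC[C@H](C)CC#C[Si](C(C)C)(C(C)C)C(C)C | intermediate
20 | [(4S)-4-methylnona-1,8-diyn-1-yl]tri(propan-2-yl)silane | C#CCCC[C@H](C)CC#C[Si](C(C)C)(C(C)C)C(C)C | intermediate
21 | dimethyl{(1E,6S)-2,6-dimethyl-9-[tri(propan-2-yl)silyl]non-1-en-8-yn-1-yl}alumane | C[Al](C)/C=C(\C)CCC[C@H](C)CC#C[Si](C(C)C)(C(C)C)C(C)C | intermediate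
22 | [(4S,8E)-9-iodo-4,8-dimethylnon-8-en-1-yn-1-yl]tri(propan-2-yl)silane | I/C=C(\C)CCC[C@H](C)CC#C[Si](C(C)C)(C(C)C)C(C)C | intermediate
23 | methyl 4-{(1R,2R)-2-[(2R,3E,5E,10S)-6,10-dimethyl-13-[tri(propan-2-yl)silyl]trideca-3,5-dien-12-yn-2-yl]cyclopropyl}butanoate | COC(=O)CCC[C@@H]1C[C@H]1[C@H](C)/C=C/C=C(\C)CCC[C@H](C)CC#C[Si](C(C)C)(C(C)C)C(C)C | intermediate
24 | silver(I) acetylide of the desilylated 23 | COC(=O)CCC[C@@H]1C[C@H]1[C@H](C)/C=C/C=C(\C)CCC[C@H](C)CC#C[Ag] | intermediate
25 | methyl 4-{(1R,2R)-2-[(2R,3E,5E,10S)-13-bromo-6,10-dimethyltrideca-3,5-dien-12-yn-2-yl]cyclopropyl}butanoate | COC(=O)CCC[C@@H]1C[C@H]1[C@H](C)/C=C/C=C(\C)CCC[C@H](C)CC#CBr | target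

## Step count and least certain steps

The route has 14 steps in total. The longest linear sequence is 8 steps, either 1 → 25 by steps 1–6, 13 and 14, or equally 13 → 25 by steps 7–14.

**Step 5 (key step).**
- What may go wrong:
  - addition of PhLi to the methyl ester or attack at sulfur before complexation with boron is complete;
  - sluggish closure of the ate complex, so that on warming elimination of sulfonic acid toward the allylic C7–H takes over;
  - partial ionisation at C6, with loss of stereospecificity.
- The fallback uses known chemistry. The ring is made by methylene transfer and C7 by catalytic SN2′ substitution. It sets out from 3 and returns at 10.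
- Luche reduction of 3 gives methyl (E)-7-hydroxyhept-5-enoate F1.
- Charette dioxaborolane-controlled Simmons–Smith cyclopropanation gives methyl 4-[(1R,2R)-2-(hydroxymethyl)cyclopropyl]butanoate F2, the same compound as A1.
- Dess–Martin oxidation gives methyl 4-[(1R,2R)-2-formylcyclopropyl]butanoate F3.
- Wittig methylenation gives methyl 4-[(1R,2S)-2-ethenylcyclopropyl]butanoate F4.
- Cross-metathesis with (E)-1,4-dibromobut-2-ene gives methyl 4-{(1R,2R)-2-[(E)-3-bromoprop-1-en-1-yl]cyclopropyl}butanoate F5.
- Copper/Taniaphos-catalysed asymmetric allylic alkylation with MeMgBr at −75 °C sets C7 and gives 10.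

**Step 2.**
- What may go wrong:
  - 1,2-addition of boron to the formyl group;
  - acetal formation with methanol;
  - weak face selection on an unbranched chain;
  - decomposition of the β-boryl aldehyde on purification.
- The fallback sets out from 1 and returns at 4.
- Cross-metathesis of 1 with N-methoxy-N-methylacrylamide gives methyl (E)-7-[methoxy(methyl)amino]-7-oxohept-5-enoate F6.
- Copper(I)/Josiphos-catalysed β-borylation (B2pin2, MeOH) gives methyl (5S)-7-[methoxy(methyl)amino]-7-oxo-5-(4,4,5,5-tetramethyl-1,3,2-dioxaborolan-2-yl)heptanoate F7.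
- Schwartz reagent reduces the amide, but not the ester, to the aldehyde 4.

**Step 3.**
- What may go wrong: an uncatalysed background reaction and modest face selection with a linear aliphatic aldehyde, which would lower the diastereomeric purity at C6/C7.
- The fallback sets out from 4 and returns at 7.
- Iridium-catalysed transfer-hydrogenative crotylation of 4 with but-3-en-2-yl acetate (isopropanol as reductant) gives the anti adduct methyl (5S,7S,8R)-7-hydroxy-8-methyl-5-(4,4,5,5-tetramethyl-1,3,2-dioxaborolan-2-yl)dec-9-enoate F8.
- Mitsunobu inversion with 4-nitrobenzoic acid gives methyl (5S,7R,8R)-8-methyl-7-[(4-nitrobenzoyl)oxy]-5-(4,4,5,5-tetramethyl-1,3,2-dioxaborolan-2-yl)dec-9-enoate F9.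
- Methanolysis (K2CO3, MeOH) gives 7.

**Step 6.**
- What may go wrong:
  - slow turnover on the allylically branched alkene;
  - consumption of 11 by self-metathesis;
  - alkene migration by ruthenium hydrides toward C7.
- The fallback sets out from 10 (with 22) and returns at 23.
- A Heck vinylation of the terminal alkene of 10 with 22 (Pd(OAc)2, Ag2CO3, DMF) forms C9–C10 directly and replaces steps 6 and 13. No new compound is made (F0).

**Step 14.**
- What may go wrong:
  - attack of electrophilic bromine on the electron-rich trisubstituted diene;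
  - silver-induced isomerisation of the diene.
- The fallback sets out from 23 and returns at 25.
- TBAF gives methyl 4-{(1R,2R)-2-[(2R,3E,5E,10S)-6,10-dimethyltrideca-3,5-dien-12-yn-2-yl]cyclopropyl}butanoate F10.
- F10 is brominated with PPh3/CBr4. In this system tribromomethanide deprotonates the alkyne and the acetylide takes bromine from the bromophosphonium ion. Neither silver nor an N–Br electrophile is present.

## Further compounds

F1 | step 5 | methyl (E)-7-hydroxyhept-5-enoate | COC(=O)CCC/C=C/CO
F2 | step 5 | methyl 4-[(1R,2R)-2-(hydroxymethyl)cyclopropyl]butanoate | COC(=O)CCC[C@@H]1C[C@H]1CO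
F3 | step 5 | methyl 4-[(1R,2R)-2-formylcyclopropyl]butanoate | COC(=O)CCC[C@@H]1C[C@H]1C=O
F4 | step 5 | methyl 4-[(1R,2S)-2-ethenylcyclopropyl]butanoate | COC(=O)CCC[C@@H]1C[C@H]1C=C
F5 | step 5 | methyl 4-{(1R,2R)-2-[(E)-3-bromoprop-1-en-1-yl]cyclopropyl}butanoate | COC(=O)CCC[C@@H]1C[C@H]1/C=C/CBr
F6 | step 2 | methyl (E)-7-[methoxy(methyl)amino]-7-oxohept-5-enoate | COC(=O)CCC/C=C/C(=O)N(C)OC
F7 | step 2 | methyl (5S)-7-[methoxy(methyl)amino]-7-oxo-5-(4,4,5,5-tetramethyl-1,3,2-dioxaborolan-2-yl)heptanoate | COC(=O)CCC[C@@H](CC(=O)N(C)OC)B1OC(C)(C)C(C)(C)O1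
F8 | step 3 | methyl (5S,7S,8R)-7-hydroxy-8-methyl-5-(4,4,5,5-tetramethyl-1,3,2-dioxaborolan-2-yl)dec-9-enoate | COC(=O)CCC[C@@H](C[C@H](O)[C@H](C)C=C)B1OC(C)(C)C(C)(C)O1
F9 | step 3 | methyl (5S,7R,8R)-8-methyl-7-[(4-nitrobenzoyl)oxy]-5-(4,4,5,5-tetramethyl-1,3,2-dioxaborolan-2-yl)dec-9-enoate | COC(=O)CCC[C@@H](C[C@@H](OC(=O)c1ccc(cc1)[N+](=O)[O-])[C@H](C)C=C)B1OC(C)(C)C(C)(C)O1
F0 | step 6 | none | none
F10 | step 14 | methyl 4-{(1R,2R)-2-[(2R,3E,5E,10S)-6,10-dimethyltrideca-3,5-dien-12-yn-2-yl]cyclopropyl}butanoate | COC(=O)CCC[C@@H]1C[C@H]1[C@H](C)/C=C/C=C(\C)CCC[C@H](C)CC#C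
A1 | alternative 1 | methyl 4-[(1R,2R)-2-(hydroxymethyl)cyclopropyl]butanoate | COC(=O)CCC[C@@H]1C[C@H]1CO
A2 | alternative 1 | methyl 4-{(1R,2R)-2-[(2S)-1-oxopropan-2-yl]cyclopropyl}butanoate | COC(=O)CCC[C@@H]1C[C@H]1[C@H](C)C=O
A3 | alternative 2 | (Z)-but-2-en-1-yl (3S)-7-[(tert-butyldimethylsilyl)oxy]-3-hydroxyheptanoate | CC(C)(C)[Si](C)(C)OCCCC[C@H](O)CC(=O)OC/C=C\C
A4 | alternative 2 | (2S,3S)-2-[(2R)-but-3-en-2-yl]-7-[(tert-butyldimethylsilyl)oxy]-3-hydroxyheptanoic acid | CC(C)(C)[Si](C)(C)OCCCC[C@H](O)[C@H]([C@H](C)C=C)C(O)=O
A5 | alternative 3 | tert-butyl{[(5R,6E)-7-iodo-5-(methoxymethoxy)hept-6-en-1-yl]oxy}dimethylsilane | CC(C)(C)[Si](C)(C)OCCCC[C@@H](OCOC)/C=C/I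
A6 | alternative 3 | tert-butyl(4-{(1R,2R)-2-[(2S)-but-3-en-2-yl]cyclopropyl}butoxy)dimethylsilane | CC(C)(C)[Si](C)(C)OCCCC[C@@H]1C[C@H]1[C@@H](C)C=C
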